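Suppose target is starting material holding dissolved gas in a fast balance: then target, divided by starting material left and by gas in solution, keeps one value at any charge. I call that quotient the holding constant, an apparent equilibrium constant, and I test how far it carries.

| setting | larch | elm | south-west | south | east | south-east |
|---|---|---|---|---|---|---|
| starting material | 0.039 M | 0.30 M | 0.060 M | 0.12 M | 0.25 M | 0.50 M |
| second substrate | 1 equiv | 1 equiv | 1.00 equiv | 1.00 equiv | 1.00 equiv | 1.00 equiv |
| gas | 5.3 mM (held) | 5.3 mM (held) | 5.3 mM (held) | 5.3 mM (held) | 5.3 mM (held) | 5.3 mM (held) |
| remark | run made earlier | run made earlier |  |  |  |  |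
| time |  |  | 4.0 h | 4.0 h | 4.0 h | 4.0 h |

| run | time / h | target / % |
|---|---|---|
| larch | 0.200 | 5.9 |
| larch | 0.667 | 10.9 |
| larch | 1.00 | 13.4 |
| larch | 1.50 | 13.5 |
| larch | 2.50 | 13.6 |
| larch | 3.00 | 15.0 |
| larch | 4.00 | 14.5 |
| elm | 0.333 | 2.1 |
| elm | 0.500 | 1.6 |
| elm | 0.667 | 4.0 |
| elm | 1.00 | 4.6 |
| elm | 1.50 | 3.8 |
| elm | 2.50 | 6.1 |
| elm | 4.00 | 4.6 |

(each reading ± 1 percentage point)

- the numbers in the tables scatter with a standard deviation of 1 percentage point
- at the start none of the gas is in solution
- "hardly changes" means that all values lie within two and a half points (for a concentration: within two and a half percent of the largest)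

- [target] at the end for south-west, south, east, south-east, in this order
- how that number moves from the first to the last of them (hardly changes / rises all the way / falls, then rises / falls all the way / rises, then falls)

From 1.00 h on, the larch run stands near 14.0% of its charge. If target is the sole loss of starting material, target over starting material left is 0.163. I take gas in solution in larch to be at saturation, 5.3 mM, which makes the holding constant, target per starting material left per gas in solution, 30.7 M⁻¹.

The elm run stands near 4.78% from 1.00 h on, so its ratio is 0.0501. The constant then puts gas in solution in elm at 1.63 mM, less than saturation.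

The ratio therefore falls from the larch run to the elm run. I let it fall as a hyperbola through both runs, with scale charge 0.0772 M and zero-charge ratio 0.245. As my own estimate, that gives target of 7.27 mM, 10.5 mM, 13.7 mM and 15.9 mM for south-west, south, east and south-east.

The weak link is starting material left: no reading shows it, and I have set it to charge less target. So I reforge the rule to leave that amount open, and I carry this: target equals holding constant times starting material left times gas in solution, while the balance stands.

The forecast gives 0.007 M, 0.0098 M, 0.0133 M and 0.0168 M, shape rises all the way, in its words “rising throughout”. It stands near my row, but both come from the same two plateaus, so that closeness checks nothing.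

The flask gives 0.00713 M, 0.0115 M, 0.0162 M and 0.0156 M: the shape is rises, then falls, and the row turns at 0.34 M of starting material.

    second substrate + partner ⇌ second product (K = 360 M⁻¹, k = 1.40 M⁻¹ min⁻¹)
    starting material + partner ⇌ target (K = 35.0 M⁻¹, k = 3.50 M⁻¹ min⁻¹)
    gas ⇌ partner, rate k3*(csat - [partner]) (kL = 0.130 min⁻¹)
    second substrate ⇌ dormant form (K = 17.0, k = 0.0160 min⁻¹)
    starting material + target → side product (k = 0.0880 M⁻¹ min⁻¹)

In south-west at 0.556 h, target falls back 21 times faster than it goes on. At the end of south-west, the step joining starting material and partner, the gas in solution, has by itself a relaxation half-life, both ways together, of 2.68 min, short against 4.0 h. The holding constant times starting material left and partner at the end of south-west gives 6.42 mM, against target 0.00713 M. At the end of south-east it gives 17.5 mM against target 0.0156 M, with 60.6% of the starting material charged left and side product, counted as two, at 36.3%.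

The numbers in the tables stem from a simulated flask with made-up constants.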